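**Retrosynthetic overview**
1. Target 10 ⇐ hexabenzyl ether 9 by neutral global hydrogenolysis (last step, α-stereocentres untouched).
2. meso-9 ⇐ furan 6: [4+2] addition of singlet O2 (two new C–O bonds), syn delivery of H2 to the ring-locked C=C, then O–O reduction; both C=O groups and both stereocentres arise here.
3. Furan 6 ⇐ 1,4-diketone 5 (any dl/meso ratio) by Paal–Knorr C–O ring closure, which erases the stereochemistry; 5 ⇐ oxidative enolate dimerisation of ketone 3.
4. Ketone 3 ⇐ acetophenone 1 + benzylic alcohol 2 (hydrogen-borrowing α-alkylation).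
5. Ring order: the furan is closed in step 2, turned into a 2,3,7-trioxabicyclo[2.2.1] cage and opened again in step 3; no ring other than the arenes remains.

Assumption: the SMILES encodes (2R,3S) with two identical halves, i.e. the achiral meso diastereomer, so "single enantiomer" is read as "single meso diastereomer" and the stereochemical task is meso versus dl control.

**Step 1**
Reactants: 1 1-[2,4-bis(benzyloxy)phenyl]ethan-1-one; 2 [4-(benzyloxy)phenyl]methanol (1.2 equiv)
Product: 3 1-[2,4-bis(benzyloxy)phenyl]-3-[4-(benzyloxy)phenyl]propan-1-one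
Conditions: [Cp*IrCl2]2 (1 mol %), KOH (20 mol %), PhMe, 110 °C
Reagents that add atoms: none
Why: Hydrogen-borrowing α-alkylation (alcohol dehydrogenation, Claisen–Schmidt condensation, Ir–H reduction of the chalcone C=C) gives the mono-alkylated ketone with water as the only by-product; benzyl ethers are inert and no stereocentre is formed.

**Step 2**
Reactants: 3 1-[2,4-bis(benzyloxy)phenyl]-3-[4-(benzyloxy)phenyl]propan-1-one (2 equiv)
Product: 6 2,5-bis[2,4-bis(benzyloxy)phenyl]-3,4-bis[4-(benzyloxy)benzyl]furan, via lithium Z-enolate 4 (not isolated), via dl/meso 1,4-diketone 5 (not isolated)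
Conditions: LDA (1.1 equiv), THF, −78 °C; CuCl2 (1.1 equiv), DMF, −78 °C → rt; aqueous work-up; crude, p-TsOH·H2O (10 mol %), PhMe, 80 °C, 4 Å MS
Reagents that add atoms: none
Why: Cu(II)-mediated oxidative homocoupling of the lithium enolate forms the C2–C3 bond without stereocontrol, and Paal–Knorr cyclodehydration then makes the furan C–O bond and erases both stereocentres, so dl- and meso-5 converge on one achiral furan.

**Step 3**
Reactants: 6 2,5-bis[2,4-bis(benzyloxy)phenyl]-3,4-bis[4-(benzyloxy)benzyl]furan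
Product: 9 meso-(2R,3S)-1,4-bis[2,4-bis(benzyloxy)phenyl]-2,3-bis[4-(benzyloxy)benzyl]butane-1,4-dione, via furan endoperoxide 7 (not isolated), via bicyclic ozonide 8 (not isolated)
Conditions: O2, TPP (1 mol %), hν (white LED), CH2Cl2, −78 °C; Ar purge; KO2CN=NCO2K (10 equiv), AcOH (20 equiv), −78 → −40 °C; PPh3 (1.2 equiv), −40 °C → rt
Reagents that add atoms: dioxygen O=O
Why: Proposed new method: one-pot conversion of a tetrasubstituted furan into a meso-1,4-diketone – the [4+2] cycloaddition of singlet oxygen makes the two key C–O bonds (one becomes a carbonyl oxygen) and gives cage 7, whose strained, ring-locked C5=C6 bond is reduced at low temperature by diimide through a concerted six-centre syn transfer of both hydrogens (drawn exo, syn to O7; either face gives the same result; the O–O bond is inert to diimide), so the two benzyl-bearing carbons are necessarily cis in ozonide 8, and phosphine deoxygenation of 8 releases only the meso (2R,3S) diketone; strain relief of the 7-oxanorbornene-type alkene and a large excess of diimide are expected to offset tetrasubstitution; the closest known reaction types are the [4+2] photooxygenation of furans with reductive work-up and the diimide reduction of bicyclic endoperoxides of cyclic dienes and simple furans, not yet shown for fully substituted 2,5-diarylfuran endoperoxides.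

**Step 4**
Reactants: 9 meso-(2R,3S)-1,4-bis[2,4-bis(benzyloxy)phenyl]-2,3-bis[4-(benzyloxy)benzyl]butane-1,4-dione
Product: 10 meso-(2R,3S)-1,4-bis(2,4-dihydroxyphenyl)-2,3-bis(4-hydroxybenzyl)butane-1,4-dione (CNP0406969.1)
Conditions: H2 (1 atm), 10 % Pd/C, THF/MeOH 1:1, rt
Reagents that add atoms: none
Why: Catalytic hydrogenolysis cleaves the six aryl benzyl ethers under neutral conditions, the electron-rich (then ortho-hydroxy, hydrogen-bonded) aryl ketones are reduced far more slowly, and with no acid or base present C2/C3 cannot epimerise, so the meso configuration is kept.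

**Compound list**
1 | 1-[2,4-bis(benzyloxy)phenyl]ethan-1-one (2',4'-bis(benzyloxy)acetophenone) | CC(=O)c1ccc(OCc2ccccc2)cc1OCc1ccccc1 | starting material
2 | [4-(benzyloxy)phenyl]methanol (4-(benzyloxy)benzyl alcohol) | OCc1ccc(OCc2ccccc2)cc1 | starting material
3 | 1-[2,4-bis(benzyloxy)phenyl]-3-[4-(benzyloxy)phenyl]propan-1-one | O=C(CCc1ccc(OCc2ccccc2)cc1)c1ccc(OCc2ccccc2)cc1OCc1ccccc1 | intermediate
4 | lithium (Z)-1-[2,4-bis(benzyloxy)phenyl]-3-[4-(benzyloxy)phenyl]prop-1-en-1-olate | [Li]O/C(=C\Cc1ccc(OCc2ccccc2)cc1)c1ccc(OCc2ccccc2)cc1OCc1ccccc1 | intermediate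
5 | 1,4-bis[2,4-bis(benzyloxy)phenyl]-2,3-bis[4-(benzyloxy)benzyl]butane-1,4-dione, mixture of racemic (2R,3R)/(2S,3S) and meso diastereomers (no configuration specified) | O=C(c1ccc(OCc2ccccc2)cc1OCc1ccccc1)C(Cc1ccc(OCc2ccccc2)cc1)C(Cc1ccc(OCc2ccccc2)cc1)C(=O)c1ccc(OCc2ccccc2)cc1OCc1ccccc1 | intermediate
6 | 2,5-bis[2,4-bis(benzyloxy)phenyl]-3,4-bis[4-(benzyloxy)benzyl]furan | o1c(-c2ccc(OCc3ccccc3)cc2OCc2ccccc2)c(Cc2ccc(OCc3ccccc3)cc2)c(Cc2ccc(OCc3ccccc3)cc2)c1-c1ccc(OCc2ccccc2)cc1OCc1ccccc1 | intermediate
7 | 1,4-bis[2,4-bis(benzyloxy)phenyl]-5,6-bis[4-(benzyloxy)benzyl]-2,3,7-trioxabicyclo[2.2.1]hept-5-ene (Cs-symmetric furan endoperoxide) | [C@@]12(c3ccc(OCc4ccccc4)cc3OCc3ccccc3)OO[C@@](c3ccc(OCc4ccccc4)cc3OCc3ccccc3)(O1)C(Cc1ccc(OCc3ccccc3)cc1)=C2Cc1ccc(OCc2ccccc2)cc1 | intermediate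
8 | 1,4-bis[2,4-bis(benzyloxy)phenyl]-5,6-bis[4-(benzyloxy)benzyl]-2,3,7-trioxabicyclo[2.2.1]heptane, benzyl groups cis (both endo), new H atoms exo (syn to O7), Cs-symmetric ozonide | [C@@]12(c3ccc(OCc4ccccc4)cc3OCc3ccccc3)OO[C@@](c3ccc(OCc4ccccc4)cc3OCc3ccccc3)(O1)[C@H](Cc1ccc(OCc3ccccc3)cc1)[C@@H]2Cc1ccc(OCc2ccccc2)cc1 | intermediate
9 | meso-(2R,3S)-1,4-bis[2,4-bis(benzyloxy)phenyl]-2,3-bis[4-(benzyloxy)benzyl]butane-1,4-dione | O=C(c1ccc(OCc2ccccc2)cc1OCc1ccccc1)[C@@H](Cc1ccc(OCc2ccccc2)cc1)[C@@H](Cc1ccc(OCc2ccccc2)cc1)C(=O)c1ccc(OCc2ccccc2)cc1OCc1ccccc1 | intermediate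
10 | meso-(2R,3S)-1,4-bis(2,4-dihydroxyphenyl)-2,3-bis(4-hydroxybenzyl)butane-1,4-dione | O=C(c1ccc(O)cc1O)[C@@H](Cc1ccc(O)cc1)[C@@H](Cc1ccc(O)cc1)C(=O)c1ccc(O)cc1O | target

**Step count and risks**
Total steps: 4. Longest linear sequence: 4 (fully linear, 1 → 3 → 6 → 9 → 10).

Steps most likely to fail:

Step 3 (the proposed new step). The risks are that diimide reacts too slowly with the tetrasubstituted alkene of 7, or that 7 decomposes before it is reduced. The fallback uses known chemistry and sets out from furan 6. The same photooxygenation gives 7, which is quenched at −78 °C with Me2S. This known reductive opening of furan endoperoxides gives the ring-derived cis-enedione (Z)-1,4-bis[2,4-bis(benzyloxy)phenyl]-2,3-bis[4-(benzyloxy)benzyl]but-2-ene-1,4-dione F1, which is kept cold and dark to avoid Z→E isomerisation. Hydrogenation of F1 (H2, Pd/C, THF/MeOH) adds H2 syn to the Z-alkene (Z plus syn gives meso) and cleaves the six benzyl ethers in the same flask. The fallback therefore comes back to the route at target 10, without passing through 9. Any 7 left unreduced in the main step 3 is converted by PPh3 into this same F1 and is funnelled to 10 in step 4 in the same way.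

Step 2. The risks are a low-yielding Cu(II) coupling of the α-branched enolate and partial debenzylation during acid cyclisation. The fallback sets out from ketone 3 and replaces the oxidative coupling by a polar two-component coupling. α-Bromination of 3 (CuBr2, EtOAc/CHCl3, reflux) gives racemic 2-bromo-1-[2,4-bis(benzyloxy)phenyl]-3-[4-(benzyloxy)phenyl]propan-1-one F2. SN2 C-alkylation of lithium enolate 4 (from a second equivalent of 3, LDA, THF/DMPU, −78 → 0 °C) with F2 gives diketone 5, whose diastereomer ratio is irrelevant. The fallback comes back at 5, which is closed to furan 6 as before.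

Step 1. The risks are over-reduction of the ketone by transfer hydrogenation or incomplete alkylation. The fallback sets out from acetophenone 1 and uses the classical two-stage route. Claisen–Schmidt condensation with commercial 4-(benzyloxy)benzaldehyde (KOH, EtOH, rt) gives (E)-1-[2,4-bis(benzyloxy)phenyl]-3-[4-(benzyloxy)phenyl]prop-2-en-1-one F3. Chemoselective alkene hydrogenation with Wilkinson's catalyst (H2, RhCl(PPh3)3, PhMe/EtOH), which spares the benzyl ethers and the ketone, comes back at 3.

**Further compounds**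
F1 | step 3 | (Z)-1,4-bis[2,4-bis(benzyloxy)phenyl]-2,3-bis[4-(benzyloxy)benzyl]but-2-ene-1,4-dione | O=C(c1ccc(OCc2ccccc2)cc1OCc1ccccc1)/C(Cc1ccc(OCc2ccccc2)cc1)=C(Cc1ccc(OCc2ccccc2)cc1)\C(=O)c1ccc(OCc2ccccc2)cc1OCc1ccccc1
F2 | step 2 | rac-2-bromo-1-[2,4-bis(benzyloxy)phenyl]-3-[4-(benzyloxy)phenyl]propan-1-one | O=C(C(Br)Cc1ccc(OCc2ccccc2)cc1)c1ccc(OCc2ccccc2)cc1OCc1ccccc1
F3 | step 1 | (E)-1-[2,4-bis(benzyloxy)phenyl]-3-[4-(benzyloxy)phenyl]prop-2-en-1-one | O=C(/C=C/c1ccc(OCc2ccccc2)cc1)c1ccc(OCc2ccccc2)cc1OCc1ccccc1
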